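## The problem

Compound 26 is a germacrane-type ester built on a single ten-membered carbocycle, numbered here C1–C10 so that C4(Me)–C5 carry the epoxide, C6 the 4-hydroxybenzoate, C7 the isopropyl group, C8=C9 the E-alkene and C10 the methyl carbinol. The ring has to be made by direct closure against transannular strain, and both ring alkenes must come out with fixed geometry: E at C8=C9 and ring-cis (Z) at C4=C5, because the cis-epoxide is derived from it. Four of the five stereocentres (C4, C5, C6, C7) are contiguous: C6 and C7 can be made together in one open-chain step, and the C6 hydroxyl can then steer the epoxide oxygen onto C4/C5, with which it is erythro (ring-cis). C10 is isolated on the far side of the alkene, nothing in the molecule can control it, and it must come from a reagent or from the chiral pool. The groups that forbid rough treatment are the trisubstituted epoxide (acid, Lewis acid, transannular attack by the C10 hydroxyl), the tertiary allylic alcohol, the aryl ester with its free phenol (hydride, organometallics, strong base) and, before epoxidation, the C4=C5/C8=C9 1,5-diene with oxygen on C6, which can cyclise transannularly under acid, undergo Cope rearrangement on heating and, as the naked C6 alkoxide, contract by oxy-Cope rearrangement. Epoxide and ester therefore have to arrive last, in that order, under buffered conditions. The feature that opens the ring to a mild closure is that C3 is a plain methylene on the fully substituted alkene carbon C4: a Z-iodoalkene at C4 and a borane on C3, grown from a terminal C2=C3 alkene, can be joined by palladium with the C4=C5 geometry already fixed and without creating a stereocentre.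

## Retrosynthesis

**Ester and phenol.** The C6–O acyl bond is cut first, after re-masking the phenol: 26 goes back to the silyl ether 25 and then to the epoxy diol 21 and the acid 24. Acid 24 is one operation from 4-hydroxybenzoic acid 22 through the silyl ester 23. The ester comes last because it would not survive the hydride, borane and aqueous-base steps, and because acylating earlier would remove the C6 hydroxyl as a directing group for the epoxide. The forward reaction must only tell a secondary from a tertiary hydroxyl and free the phenol without attacking epoxide or ester.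

**Epoxide.** The C4–O and C5–O bonds are cut next: 21 goes back to the diene diol 20, and 20 to the bis-silyl ether 19. The epoxide is erythro to C6–OH, which is what a hydroxyl-directed, tartrate-matched titanium epoxidation delivers. The tertiary C10 hydroxyl is not a substrate for that catalyst, so C8=C9 should be left alone. Epoxidising a protected or acylated diene would give up this control. The forward steps must release the diol without forming the C6 alkoxide and must epoxidise a Z-trisubstituted ring alkene on one face.

**Ring (key cut).** Macrocycle 19 is opened at C3–C4 to the open-chain iodo triene 17, by way of the borane 18. The neighbouring cuts are weaker: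
- C4=C5 by carbonyl coupling gives no control of alkene geometry.
- C8=C9 by metathesis lies next to the quaternary C10.
- C1–C2 or C2–C3 by alkylation needs an activating group that must later be removed.
- C5–C6 or C6–C7 would create a stereocentre in the ring-closing event.

C3–C4 joins a methylene to an sp2 carbon whose only stereochemical content, the alkene geometry, is set beforehand. Compound 17 has no ring and already holds C6, C7, C10 and both alkene geometries. The forward step needs hydroboration of one alkene out of three, retention at C4, and end-to-end coupling faster than intermolecular coupling.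

**C10–C1 and C8=C9.** Compound 17 is the triethylsilyl ether of 16. Cutting the allyl group (C10–C1) from 16 gives the E-enone 15, and cutting C8=C9 gives aldehyde 13 and the commercial phosphonate 14. This places the isolated C10 centre on a methyl ketone whose two substituents (methyl and a branched alkenyl group) differ enough for a chiral-diol-catalysed allylboration. Bringing C10 in as a chiral-pool aldehyde and joining at C8=C9 by a sulfone olefination would fix the configuration beyond doubt but costs two more steps; it is kept as the reserve. The forward reactions need E-selective olefination without epimerising C7 and reagent-controlled addition to one ketone face.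

**C6–C7.** Aldehyde 13 comes from alcohol 12, silyl ether 11 and aldol adduct 10 by routine changes. Cutting C6–C7 in 10 gives the N-isovaleryl oxazolidinone 8 and (Z)-3-iodobut-2-enal 4. Along C8–C7–C6–C5 the isopropyl group and the C6 oxygen are syn, which is the relationship an Evans aldol gives, so one step sets both centres and brings in the Z-iodoalkene intact. Setting C7 by alkylation and C6 by adding a propynyl nucleophile to the α-branched aldehyde would be longer and would rely on weak 1,2-induction at C6. The forward reaction needs a Z-enolate, auxiliary control of the face, and an iodoenal that keeps its geometry.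

**Small pieces.** Enal 4 comes from (Z)-3-iodobut-2-en-1-ol 3, made from but-2-yn-1-ol 1 by hydroxyl-directed trans-hydroalumination (alanate 2) and iodination, which fixes the Z geometry. Imide 8 comes from (R)-4-benzyloxazolidin-2-one 5 and 3-methylbutanoyl chloride 6 through the lithium salt 7.

## Roads not taken

**Alternative 1:** Retro-[3,3] shift: the C6–C7 bond is cut and C4–C9 is closed, giving the cis-1,2-dialkenylcyclohexane-1,3-diol A1. Forward, the potassium alkoxide of A1 (KH, 18-crown-6) would undergo anionic oxy-Cope ring expansion, and PhNTf2 would trap the C4 enolate as the ten-membered enol triflate A2; a methyl cross-coupling would then install the C4 methyl group.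
- Merits: the ring forms unimolecularly from a six-membered ring, so no dilution is needed. A chair transition state would set C6, C7 and both ring alkene geometries at once from an E-enol ether and an E-alkene. The enolate is trapped regiospecifically.
- Weak points: A1 carries three contiguous ring stereocentres (C4, C9, C10) and two defined alkene geometries, and would take longer to make than the whole open chain 17. The cis-dialkenyl substrate must pass through the chair that places ring carbon C3 axial; a competing boat would erode C6, C7 and the C4=C5 geometry. The free C10 hydroxyl means the rearrangement runs on a dialkoxide. An extra step is needed for the methyl group.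
- Comparison: as a ring-forming event this road is better than the chosen one. The chosen plan sets against it a linear precursor made by standard asymmetric reactions, with each stereocentre set where it can be checked. Its own liability is the macrocyclisation.

**Alternative 2:** The C1–C2 bond is cut, giving the open-chain epoxy sulfone A3. Forward, the C2 carbanion (LiN(iPr)2) would open the terminal epoxide at its methylene in an intramolecular SN2 reaction, giving the macrocyclic hydroxy sulfone A4 as both C2 epimers and releasing the C10 alkoxide.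
- Merits: the C10 centre rides in as an epoxide and the tertiary alcohol appears without a protecting group. Stabilised-carbanion alkylations are a proven way into ten-membered carbocycles. Like the chosen step, the closure creates no lasting stereocentre.
- Weak points: the epoxide in A3 is a vinyl epoxide, so SN2' attack at C8 and base-induced isomerisation compete with attack at the hindered 2,2-disubstituted terminus. The enantiopure 2-alkenyl-2-methyloxirane has no directing group for its own synthesis. The sulfone must be put on and then removed reductively next to allylic oxygen functions. The Z-trisubstituted C4=C5 alkene still has to be built first, most simply from the same iodoalkene.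
- Comparison: the two roads are equal in stereochemical neutrality. The chosen plan needs no auxiliary group and no regiochemical decision at an epoxide, and is about two steps shorter.

**Alternative 3:** The C4=C5 double bond is cut to the keto aldehyde A5. Forward, low-valent titanium (TiCl3, zinc–copper couple) would couple the C5 aldehyde with the C4 methyl ketone to the macrocyclic diene A6.
- Merits: A5 is the simplest precursor of all, with no iodoalkene and only carbonyl chemistry. McMurry coupling is among the most reliable closures for strained medium rings and is as good as or better than a palladium macrocyclisation in that respect.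
- Weak points: the geometry of the new trisubstituted alkene is decided by ring strain on the metal surface, not by the substrate, and the cis-epoxide depends on it. The α-alkoxy aldehyde in A5 is prone to epimerisation at C6 and to reductive loss of the C6 oxygen. The allylic ether formed in A6 is itself open to deoxygenation by the large excess of reductant.
- Comparison: against the better ring-closing power of this road, the chosen plan sets a Z geometry at C4=C5 fixed before closure and conditions that leave the C6 oxygen and C7 untouched.

Key step: step 11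

Assumption: the (R)-3,3'-dibromo-BINOL catalyst of step 9 is taken to deliver allyl to the Re face of the methyl ketone (alkenyl in the place of aryl, as with aryl methyl ketones); should the first analysis of 16 show the opposite sense, the antipodal catalyst is used with no other change.

Names of the ring compounds 19–21, 25 and 26 use the ring numbering C1–C10 defined under "The problem".

## Route

Step 1
Reactants: 1 but-2-yn-1-ol
Product: 3 (Z)-3-iodobut-2-en-1-ol, via cyclic alkenylalanate 2 (not isolated)
Conditions: NaAlH2(OCH2CH2OMe)2, THF, 0 °C to rt; then I2, −78 to 0 °C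
Reagents that add atoms: iodine, II
Why: Hydroxyl-directed trans-hydroalumination of the propargylic alcohol places aluminium on the distal alkyne carbon (the future C4), anti to the delivered hydride. Iodinolysis of the carbon–aluminium bond with retention gives the Z-iodoalkene that becomes the ring-cis C4=C5 bond.

Step 2
Reactants: 3 (Z)-3-iodobut-2-en-1-ol
Product: 4 (Z)-3-iodobut-2-enal
Conditions: MnO2, CH2Cl2, rt, dark; solution used at once
Reagents that add atoms: none
Why: Allylic oxidation with activated manganese dioxide is neutral and leaves the carbon–iodine bond and the alkene geometry alone; the volatile, light-sensitive enal is not stored.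

Step 3
Reactants: 5 (R)-4-benzyloxazolidin-2-one; 6 3-methylbutanoyl chloride
Product: 8 (R)-4-benzyl-3-(3-methylbutanoyl)oxazolidin-2-one, via lithiated oxazolidinone 7 (not isolated)
Conditions: n-BuLi, THF, −78 °C; then 6, −78 to 0 °C
Reagents that add atoms: none
Why: Standard N-acylation of the lithiated auxiliary by the acid chloride; the stereocentre of the auxiliary is not involved.

Step 4
Reactants: 8 (R)-4-benzyl-3-(3-methylbutanoyl)oxazolidin-2-one; 4 (Z)-3-iodobut-2-enal
Product: 10 (R)-4-benzyl-3-[(2R,3R,4Z)-3-hydroxy-5-iodo-2-(propan-2-yl)hex-4-enoyl]oxazolidin-2-one, via dibutylboron Z-enolate 9 (not isolated)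
Conditions: Bu2BOTf, iPr2NEt, CH2Cl2, −78 to 0 °C; then 4, −78 to −10 °C; pH 7 buffer, MeOH, H2O2, 0 °C
Reagents that add atoms: none
Why: Evans syn aldol: the Z-boron enolate reacts through a Zimmerman–Traxler chair with the auxiliary carbonyl turned away from the enolate oxygen, and the aldehyde takes the enolate face remote from the benzyl group. The (R)-auxiliary should therefore give the syn adduct with the C7 (isopropyl) and C6 (hydroxyl) configurations of the target in one step.

Step 5
Reactants: 10 (R)-4-benzyl-3-[(2R,3R,4Z)-3-hydroxy-5-iodo-2-(propan-2-yl)hex-4-enoyl]oxazolidin-2-one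
Product: 11 (R)-4-benzyl-3-[(2R,3R,4Z)-3-(tert-butyldimethylsilyloxy)-5-iodo-2-(propan-2-yl)hex-4-enoyl]oxazolidin-2-one
Conditions: TBSOTf, 2,6-lutidine, CH2Cl2, −78 to 0 °C
Reagents that add atoms: tert-butyldimethylsilyl trifluoromethanesulfonate, CC(C)(C)[Si](C)(C)OS(=O)(=O)C(F)(F)F
Why: Silyl triflate with a hindered base silylates the hindered aldol hydroxyl without retro-aldol cleavage. The TBS ether protects C6–O through the hydride, base and palladium steps and keeps the later 1,5-diene free of alkoxide.

Step 6
Reactants: 11 (R)-4-benzyl-3-[(2R,3R,4Z)-3-(tert-butyldimethylsilyloxy)-5-iodo-2-(propan-2-yl)hex-4-enoyl]oxazolidin-2-one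
Product: 12 (2S,3R,4Z)-3-(tert-butyldimethylsilyloxy)-5-iodo-2-(propan-2-yl)hex-4-en-1-ol
Conditions: LiBH4, THF/MeOH (20:1), 0 °C
Reagents that add atoms: none
Why: Borohydride cleaves the N-acyloxazolidinone reductively at the exocyclic carbonyl, giving the C8 alcohol and returning auxiliary 5. The iodoalkene and silyl ether are inert and C7 is not epimerised.

Step 7
Reactants: 12 (2S,3R,4Z)-3-(tert-butyldimethylsilyloxy)-5-iodo-2-(propan-2-yl)hex-4-en-1-ol
Product: 13 (2R,3R,4Z)-3-(tert-butyldimethylsilyloxy)-5-iodo-2-(propan-2-yl)hex-4-enal
Conditions: Dess–Martin periodinane, CH2Cl2, 0 °C to rt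
Reagents that add atoms: none
Why: Dess–Martin oxidation is near-neutral and should give the α-branched aldehyde without epimerising C7 or eliminating the β-silyloxy group; the aldehyde is used directly.

Step 8
Reactants: 13 (2R,3R,4Z)-3-(tert-butyldimethylsilyloxy)-5-iodo-2-(propan-2-yl)hex-4-enal; 14 dimethyl (2-oxopropyl)phosphonate
Product: 15 (3E,5S,6R,7Z)-6-(tert-butyldimethylsilyloxy)-8-iodo-5-(propan-2-yl)nona-3,7-dien-2-one
Conditions: Ba(OH)2, THF/H2O (40:1), rt
Reagents that add atoms: none
Why: Horner–Wadsworth–Emmons olefination with the stabilised keto-phosphonate gives the E-enone (the C8=C9 bond). The mild barium hydroxide activation is suited to epimerisable α-branched, β-silyloxy aldehydes.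

Step 9
Reactants: 15 (3E,5S,6R,7Z)-6-(tert-butyldimethylsilyloxy)-8-iodo-5-(propan-2-yl)nona-3,7-dien-2-one
Product: 16 (4R,5E,7S,8R,9Z)-8-(tert-butyldimethylsilyloxy)-10-iodo-4-methyl-7-(propan-2-yl)undeca-1,5,9-trien-4-ol
Conditions: allylB(OiPr)2, (R)-3,3'-Br2-BINOL (15 mol %), PhMe/PhCF3 (3:1), −35 °C
Reagents that add atoms: allyldiisopropoxyborane, C=CCB(OC(C)C)OC(C)C
Why: Chiral-diol-catalysed allylboration of a ketone: the boronate exchanges one isopropoxy group for the BINOL and reacts through a closed chair with the branched alkenyl group equatorial and methyl axial, so the catalyst alone selects the ketone face. Addition to the Re face (O > alkenyl > methyl) sets 10R; C7 and C6 are three and four bonds from the carbonyl and should not interfere, and allylboronates add 1,2 to enones. The boronate is prepared beforehand from allylmagnesium bromide and triisopropyl borate.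

Step 10
Reactants: 16 (4R,5E,7S,8R,9Z)-8-(tert-butyldimethylsilyloxy)-10-iodo-4-methyl-7-(propan-2-yl)undeca-1,5,9-trien-4-ol
Product: 17 (4R,5E,7S,8R,9Z)-8-(tert-butyldimethylsilyloxy)-10-iodo-4-methyl-7-(propan-2-yl)-4-(triethylsilyloxy)undeca-1,5,9-triene
Conditions: TESOTf, 2,6-lutidine, CH2Cl2, −78 to 0 °C
Reagents that add atoms: triethylsilyl trifluoromethanesulfonate, CC[Si](CC)(CC)OS(=O)(=O)C(F)(F)F
Why: Silyl triflate and 2,6-lutidine silylate the tertiary allylic alcohol. The TES ether stops the hydroxyl from consuming borane and from forming an alkoxide during the coupling.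

Step 11
Reactants: 17 (4R,5E,7S,8R,9Z)-8-(tert-butyldimethylsilyloxy)-10-iodo-4-methyl-7-(propan-2-yl)-4-(triethylsilyloxy)undeca-1,5,9-triene
Product: 19 (6R,7S,10R,4Z,8E)-6-(tert-butyldimethylsilyloxy)-4,10-dimethyl-7-(propan-2-yl)-10-(triethylsilyloxy)cyclodeca-4,8-diene, via B-alkyl-9-BBN borane 18 (not isolated)
Conditions: 9-BBN-H, THF, 0 °C to rt; then slow addition to PdCl2(dppf) (20 mol %), AsPh3, Cs2CO3, DMF/THF/H2O, 45 °C, final 2 mM
Reagents that add atoms: none
Why: 9-BBN-H adds anti-Markovnikov to the only monosubstituted alkene and puts boron on C3; the E-disubstituted C8=C9 alkene between two branched carbons and the iodoalkene are far slower, so 18 should form chemoselectively. Zerovalent palladium then inserts into the C4–iodine bond with retention of the Z geometry, aqueous carbonate turns the borane into a borate that hands the primary alkyl group to divalent palladium, and reductive elimination from the alkyl(alkenyl)palladium forms C3–C4. The closest known reaction type is the intramolecular B-alkyl Suzuki–Miyaura macrocyclisation of ω-boryl alkenyl iodides under PdCl2(dppf)/AsPh3/aqueous carbonate conditions. The ten-membered ring closes end to end: intramolecular transmetalation gives an eleven-membered palladacycle that contracts to the carbocycle on reductive elimination, a macrocyclisation outside the exo/endo classes of small rings. No stereocentre is formed; C6, C7 and C10 are spectators, and the only stereochemical demand is retention at C4, which oxidative addition and reductive elimination at sp2 carbon provide. Ring closure must outrun intermolecular coupling; this is secured by slow addition of 18 at high dilution and helped by the Z-iodoalkene, the E-alkene and the fully substituted C10, which leave few rotatable bonds and turn the two ends toward each other. Both oxygens stay silylated so that no alkoxide of the 1,5-diene can form under the basic conditions, and the temperature is held at or below 45 °C to keep the cyclodeca-1,5-diene from Cope rearrangement.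

Step 12
Reactants: 19 (6R,7S,10R,4Z,8E)-6-(tert-butyldimethylsilyloxy)-4,10-dimethyl-7-(propan-2-yl)-10-(triethylsilyloxy)cyclodeca-4,8-diene
Product: 20 (6R,7S,10R,4Z,8E)-4,10-dimethyl-7-(propan-2-yl)cyclodeca-4,8-diene-6,10-diol
Conditions: HF·pyridine, pyridine, THF, 0 °C to rt
Reagents that add atoms: none
Why: Fluoride buffered by excess pyridine cleaves the tertiary TES ether and the secondary TBS ether without producing a free alkoxide, which at C6 would trigger anionic oxy-Cope contraction of the 1,5-diene. The medium is also not acidic enough for transannular cyclisation.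

Step 13
Reactants: 20 (6R,7S,10R,4Z,8E)-4,10-dimethyl-7-(propan-2-yl)cyclodeca-4,8-diene-6,10-diol
Product: 21 (4S,5R,6R,7S,10R,8E)-4,5-epoxy-4,10-dimethyl-7-(propan-2-yl)cyclodec-8-ene-6,10-diol
Conditions: Ti(OiPr)4 (50 mol %), D-(−)-diisopropyl tartrate (60 mol %), t-BuOOH, 4 Å MS, CH2Cl2, −20 °C
Reagents that add atoms: tert-butyl hydroperoxide, CC(C)(C)OO
Why: Katsuki–Sharpless epoxidation of a secondary allylic alcohol in the matched sense: the (6R)-carbinol is the fast-reacting partner of the (S,S)-tartrate complex and should give the erythro epoxy alcohol (4S,5R). This is also the ring-cis product that metal-alkoxide-directed epoxidation gives with medium-ring cis-allylic alcohols, because the C6–C7 ring bond sits on the face opposite to the delivered oxygen. The tertiary allylic C10 hydroxyl is not a competent substrate for this catalyst, so C8=C9 should be left.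

Step 14
Reactants: 22 4-hydroxybenzoic acid
Product: 24 4-(tert-butyldimethylsilyloxy)benzoic acid, via bis-silylated silyl ester 23 (not isolated)
Conditions: TBSCl (2.2 equiv), imidazole, DMF, rt; then AcOH, THF/H2O, rt
Reagents that add atoms: tert-butyldimethylsilyl chloride, CC(C)(C)[Si](C)(C)Cl
Why: Phenol and acid are both silylated; the silyl ester is far more labile than the aryl silyl ether and is hydrolysed selectively by aqueous acetic acid, leaving the phenol masked for the coupling.

Step 15
Reactants: 21 (4S,5R,6R,7S,10R,8E)-4,5-epoxy-4,10-dimethyl-7-(propan-2-yl)cyclodec-8-ene-6,10-diol; 24 4-(tert-butyldimethylsilyloxy)benzoic acid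
Product: 25 (4S,5R,6R,7S,10R,8E)-4,5-epoxy-10-hydroxy-4,10-dimethyl-7-(propan-2-yl)cyclodec-8-en-6-yl 4-(tert-butyldimethylsilyloxy)benzoate
Conditions: EDC·HCl, DMAP, CH2Cl2, 0 °C to rt
Reagents that add atoms: none
Why: Steglich esterification: the secondary C6 hydroxyl reacts with the DMAP-activated acyl donor while the tertiary C10 hydroxyl does not. No base strong enough for Payne rearrangement or epoxide opening is present.

Step 16
Reactants: 25 (4S,5R,6R,7S,10R,8E)-4,5-epoxy-10-hydroxy-4,10-dimethyl-7-(propan-2-yl)cyclodec-8-en-6-yl 4-(tert-butyldimethylsilyloxy)benzoate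
Product: 26 (4S,5R,6R,7S,10R,8E)-4,5-epoxy-10-hydroxy-4,10-dimethyl-7-(propan-2-yl)cyclodec-8-en-6-yl 4-hydroxybenzoate
Conditions: TBAF, AcOH, THF, 0 °C
Reagents that add atoms: none
Why: Aryl silyl ethers are cleaved by fluoride rapidly at 0 °C; acetic acid buffers the phenoxide so that the benzoate and the epoxide should not be attacked, and the tertiary alcohol is unaffected.

## Compound list

1 | but-2-yn-1-ol | CC#CCO | starting material
2 | sodium cyclic alkenylalanate of 1 [2,2-bis(2-methoxyethoxy)-3-methyl-2,5-dihydro-1,2-oxaluminol-2-uide, sodium salt] | CC1=CCO[Al-]1(OCCOC)OCCOC.[Na+] | intermediate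
3 | (Z)-3-iodobut-2-en-1-ol | OC/C=C(/C)I | intermediate
4 | (Z)-3-iodobut-2-enal | O=C/C=C(/C)I | intermediate
5 | (R)-4-benzyloxazolidin-2-one | O=C1OC[C@@H](Cc2ccccc2)N1 | starting material
6 | 3-methylbutanoyl chloride | CC(C)CC(Cl)=O | starting material
7 | lithium salt of 5 (N-lithio-(R)-4-benzyloxazolidin-2-one) | [Li]N1C(=O)OC[C@H]1Cc1ccccc1 | intermediate
8 | (R)-4-benzyl-3-(3-methylbutanoyl)oxazolidin-2-one | CC(C)CC(=O)N1C(=O)OC[C@H]1Cc1ccccc1 | intermediate
9 | dibutylboron (Z)-enolate of 8 | CC(C)/C=C(\OB(CCCC)CCCC)N1C(=O)OC[C@H]1Cc1ccccc1 | intermediate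
10 | (R)-4-benzyl-3-[(2R,3R,4Z)-3-hydroxy-5-iodo-2-(propan-2-yl)hex-4-enoyl]oxazolidin-2-one | CC(C)[C@H]([C@@H](O)/C=C(/C)I)C(=O)N1C(=O)OC[C@H]1Cc1ccccc1 | intermediate
11 | (R)-4-benzyl-3-[(2R,3R,4Z)-3-(tert-butyldimethylsilyloxy)-5-iodo-2-(propan-2-yl)hex-4-enoyl]oxazolidin-2-one | CC(C)[C@H]([C@@H](O[Si](C)(C)C(C)(C)C)/C=C(/C)I)C(=O)N1C(=O)OC[C@H]1Cc1ccccc1 | intermediate
12 | (2S,3R,4Z)-3-(tert-butyldimethylsilyloxy)-5-iodo-2-(propan-2-yl)hex-4-en-1-ol | CC(C)[C@H]([C@@H](O[Si](C)(C)C(C)(C)C)/C=C(/C)I)CO | intermediate
13 | (2R,3R,4Z)-3-(tert-butyldimethylsilyloxy)-5-iodo-2-(propan-2-yl)hex-4-enal | CC(C)[C@H]([C@@H](O[Si](C)(C)C(C)(C)C)/C=C(/C)I)C=O | intermediate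
14 | dimethyl (2-oxopropyl)phosphonate | COP(=O)(CC(C)=O)OC | starting material
15 | (3E,5S,6R,7Z)-6-(tert-butyldimethylsilyloxy)-8-iodo-5-(propan-2-yl)nona-3,7-dien-2-one | CC(C)[C@H]([C@@H](O[Si](C)(C)C(C)(C)C)/C=C(/C)I)/C=C/C(C)=O | intermediate
16 | (4R,5E,7S,8R,9Z)-8-(tert-butyldimethylsilyloxy)-10-iodo-4-methyl-7-(propan-2-yl)undeca-1,5,9-trien-4-ol | CC(C)[C@H]([C@@H](O[Si](C)(C)C(C)(C)C)/C=C(/C)I)/C=C/[C@](C)(O)CC=C | intermediate
17 | (4R,5E,7S,8R,9Z)-8-(tert-butyldimethylsilyloxy)-10-iodo-4-methyl-7-(propan-2-yl)-4-(triethylsilyloxy)undeca-1,5,9-triene | CC(C)[C@H]([C@@H](O[Si](C)(C)C(C)(C)C)/C=C(/C)I)/C=C/[C@](C)(O[Si](CC)(CC)CC)CC=C | intermediate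
18 | B-alkyl-9-borabicyclo[3.3.1]nonane from 17 (boron on the former terminal alkene carbon, ring C3) | CC(C)[C@H]([C@@H](O[Si](C)(C)C(C)(C)C)/C=C(/C)I)/C=C/[C@](C)(O[Si](CC)(CC)CC)CCCB1C2CCCC1CCC2 | intermediate
19 | (6R,7S,10R,4Z,8E)-6-(tert-butyldimethylsilyloxy)-4,10-dimethyl-7-(propan-2-yl)-10-(triethylsilyloxy)cyclodeca-4,8-diene | CC(C)[C@H]1/C=C/[C@](C)(O[Si](CC)(CC)CC)CCC/C(C)=C\[C@@H]1O[Si](C)(C)C(C)(C)C | intermediate
20 | (6R,7S,10R,4Z,8E)-4,10-dimethyl-7-(propan-2-yl)cyclodeca-4,8-diene-6,10-diol | CC(C)[C@H]1/C=C/[C@](C)(O)CCC/C(C)=C\[C@@H]1O | intermediate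
21 | (4S,5R,6R,7S,10R,8E)-4,5-epoxy-4,10-dimethyl-7-(propan-2-yl)cyclodec-8-ene-6,10-diol | CC(C)[C@H]1/C=C/[C@](C)(O)CCC[C@]2(C)O[C@@H]2[C@@H]1O | intermediate
22 | 4-hydroxybenzoic acid | OC(=O)c1ccc(O)cc1 | starting material
23 | tert-butyldimethylsilyl 4-(tert-butyldimethylsilyloxy)benzoate | CC(C)(C)[Si](C)(C)OC(=O)c1ccc(O[Si](C)(C)C(C)(C)C)cc1 | intermediate
24 | 4-(tert-butyldimethylsilyloxy)benzoic acid | OC(=O)c1ccc(O[Si](C)(C)C(C)(C)C)cc1 | intermediate
25 | (4S,5R,6R,7S,10R,8E)-4,5-epoxy-10-hydroxy-4,10-dimethyl-7-(propan-2-yl)cyclodec-8-en-6-yl 4-(tert-butyldimethylsilyloxy)benzoate | CC(C)[C@H]1/C=C/[C@](C)(O)CCC[C@]2(C)O[C@@H]2[C@@H]1OC(=O)c1ccc(O[Si](C)(C)C(C)(C)C)cc1 | intermediate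
26 | (4S,5R,6R,7S,10R,8E)-4,5-epoxy-10-hydroxy-4,10-dimethyl-7-(propan-2-yl)cyclodec-8-en-6-yl 4-hydroxybenzoate (CNP0278889.1) | CC(C)[C@H]1/C=C/[C@](C)(O)CCC[C@]2(C)O[C@@H]2[C@@H]1OC(=O)c1ccc(O)cc1 | target

## Step count and least certain steps

Total: 16 steps. Longest linear sequence: 14 steps (steps 1, 2, 4–13, 15, 16); steps 3 and 14 are side branches.

**Step 11 (key step).** The most likely failure is that intermolecular coupling and protodeboronation or reduction of the iodoalkene overtake ring closure, because transmetalation from boron is slow and the ten-membered transition state is strained. The fallback keeps the C3–C4 bond but changes the organometallic and how it is made. It sets out from 17. Hydroboration with 9-BBN-H and oxidative work-up (NaBO3) would give the primary alcohol (4R,5E,7S,8R,9Z)-8-(tert-butyldimethylsilyloxy)-10-iodo-4-methyl-7-(propan-2-yl)-4-(triethylsilyloxy)undeca-5,9-dien-1-ol F1. I2, PPh3 and imidazole would convert it into the 1-iodo analogue of F1 (primary alkyl iodide) F2. Zinc dust with LiCl inserts only into the sp3 carbon–iodine bond, giving the alkylzinc iodide F3. This is cyclised by slow addition to zerovalent palladium (Pd2(dba)3, tri(2-furyl)phosphine, THF/NMP) in an intramolecular Negishi coupling, whose faster, base-free transmetalation tolerates a lower stationary concentration. The route is rejoined at 19.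

**Step 9.** The most likely failure is weak or reversed face selectivity at the ketone, because methyl and the branched alkenyl group must be told apart by the catalyst alone on a hindered, substrate-chiral enone. The fallback takes C10 from the chiral pool and makes C8=C9 by sulfone olefination. It sets out from 12 and comes back at 17.
- Mitsunobu reaction of 12 with 1-phenyl-1H-tetrazole-5-thiol (PPh3, DIAD) would give the sulfide 5-{[(2R,3R,4Z)-3-(tert-butyldimethylsilyloxy)-5-iodo-2-(propan-2-yl)hex-4-en-1-yl]sulfanyl}-1-phenyl-1H-tetrazole F4.
- Oxidation (H2O2, (NH4)6Mo7O24, EtOH) would give the corresponding sulfone F5.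
- Separately, commercial (S)-(2-methyloxiran-2-yl)methanol F6 is opened at its methylene by vinylmagnesium bromide and CuI to (R)-2-methylpent-4-ene-1,2-diol F7.
- TESOTf and 2,6-lutidine give the bis(triethylsilyl) ether of F7 F8.
- Swern conditions oxidise the primary silyl ether directly to (R)-2-methyl-2-(triethylsilyloxy)pent-4-enal F9.
- Julia–Kocienski olefination of F5 with F9 (KN(SiMe3)2, DME, −60 °C) should give the E-alkene 17 directly.

**Step 13.** The most likely failure is slow and face-unselective oxygen transfer, since a Z-trisubstituted ring alkene fits the titanium–tartrate template poorly. Lewis-acid-induced transannular opening of the epoxide by the C10 hydroxyl is a second risk. The fallback epoxidises before the hydroxyls are freed, under reagent control without a directing group. It sets out from 19. Shi epoxidation with the D-fructose-derived ketone (KHSO5, K2CO3, MeCN/dimethoxymethane/aqueous buffer, 0 °C) is expected, by analogy with 1-substituted cycloalkenes, to attack the required face and give the (4S,5R)-epoxide of 19 (bis-silyl ether) F10. TBAF in THF, now safe because the 1,5-diene is gone, would remove both silyl groups and rejoin the route at 21.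

**Step 4.** The most likely failure is Z-to-E isomerisation or addition–elimination at the β-carbon of the iodoenal under the Lewis-acidic, amine-containing conditions, which would erode the geometry on which the ring-cis alkene depends. The fallback postpones the iodoalkene. It sets out from 1 and 8 and comes back at 12.
- MnO2 oxidation of 1 gives but-2-ynal F11.
- The same Evans aldol with 8 would give (R)-4-benzyl-3-[(2R,3R)-3-hydroxy-2-(propan-2-yl)hex-4-ynoyl]oxazolidin-2-one F12.
- LiBH4 gives (2S,3R)-2-(propan-2-yl)hex-4-yne-1,3-diol F13.
- Hydroxyl-directed trans-hydroalumination with NaAlH2(OCH2CH2OMe)2 and iodination, as in step 1, gives (2S,3R,4Z)-5-iodo-2-(propan-2-yl)hex-4-ene-1,3-diol F14.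
- TBSOTf and 2,6-lutidine give the bis(tert-butyldimethylsilyl) ether of F14 F15.
- Selective cleavage of the primary silyl ether (HF·pyridine, pyridine, THF, 0 °C) rejoins the route at 12.

## Further compounds

F1 | step 11 | (4R,5E,7S,8R,9Z)-8-(tert-butyldimethylsilyloxy)-10-iodo-4-methyl-7-(propan-2-yl)-4-(triethylsilyloxy)undeca-5,9-dien-1-ol | CC(C)[C@H]([C@@H](O[Si](C)(C)C(C)(C)C)/C=C(/C)I)/C=C/[C@](C)(O[Si](CC)(CC)CC)CCCO
F2 | step 11 | 1-iodo analogue of F1 (primary alkyl iodide) | CC(C)[C@H]([C@@H](O[Si](C)(C)C(C)(C)C)/C=C(/C)I)/C=C/[C@](C)(O[Si](CC)(CC)CC)CCCI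
F3 | step 11 | alkylzinc iodide from F2 | CC(C)[C@H]([C@@H](O[Si](C)(C)C(C)(C)C)/C=C(/C)I)/C=C/[C@](C)(O[Si](CC)(CC)CC)CCC[Zn]I
F4 | step 9 | 5-{[(2R,3R,4Z)-3-(tert-butyldimethylsilyloxy)-5-iodo-2-(propan-2-yl)hex-4-en-1-yl]sulfanyl}-1-phenyl-1H-tetrazole | CC(C)[C@H]([C@@H](O[Si](C)(C)C(C)(C)C)/C=C(/C)I)CSc1nnnn1-c1ccccc1
F5 | step 9 | 5-{[(2R,3R,4Z)-3-(tert-butyldimethylsilyloxy)-5-iodo-2-(propan-2-yl)hex-4-en-1-yl]sulfonyl}-1-phenyl-1H-tetrazole | CC(C)[C@H]([C@@H](O[Si](C)(C)C(C)(C)C)/C=C(/C)I)CS(=O)(=O)c1nnnn1-c1ccccc1
F6 | step 9 | (S)-(2-methyloxiran-2-yl)methanol (commercial) | C[C@]1(CO)CO1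
F7 | step 9 | (R)-2-methylpent-4-ene-1,2-diol | C[C@](O)(CO)CC=C
F8 | step 9 | (R)-2-methyl-1,2-bis(triethylsilyloxy)pent-4-ene | C[C@](O[Si](CC)(CC)CC)(CO[Si](CC)(CC)CC)CC=C
F9 | step 9 | (R)-2-methyl-2-(triethylsilyloxy)pent-4-enal | C[C@](O[Si](CC)(CC)CC)(C=O)CC=C
F10 | step 13 | (4S,5R,6R,7S,10R,8E)-6-(tert-butyldimethylsilyloxy)-4,5-epoxy-4,10-dimethyl-7-(propan-2-yl)-10-(triethylsilyloxy)cyclodec-8-ene | CC(C)[C@H]1/C=C/[C@](C)(O[Si](CC)(CC)CC)CCC[C@]2(C)O[C@@H]2[C@@H]1O[Si](C)(C)C(C)(C)C
F11 | step 4 | but-2-ynal | CC#CC=O
F12 | step 4 | (R)-4-benzyl-3-[(2R,3R)-3-hydroxy-2-(propan-2-yl)hex-4-ynoyl]oxazolidin-2-one | CC(C)[C@H]([C@@H](O)C#CC)C(=O)N1C(=O)OC[C@H]1Cc1ccccc1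
F13 | step 4 | (2S,3R)-2-(propan-2-yl)hex-4-yne-1,3-diol | CC(C)[C@H]([C@@H](O)C#CC)CO
F14 | step 4 | (2S,3R,4Z)-5-iodo-2-(propan-2-yl)hex-4-ene-1,3-diol | CC(C)[C@H]([C@@H](O)/C=C(/C)I)CO
F15 | step 4 | (2S,3R,4Z)-1,3-bis(tert-butyldimethylsilyloxy)-5-iodo-2-(propan-2-yl)hex-4-ene | CC(C)[C@H]([C@@H](O[Si](C)(C)C(C)(C)C)/C=C(/C)I)CO[Si](C)(C)C(C)(C)C
A1 | alternative 1 | cis-1,2-dialkenylcyclohexane-1,3-diol: 1-[(E)-2-(4-methoxybenzyloxy)ethenyl]-3-methyl-2-[(E)-3-methylbut-1-enyl]cyclohexane-1,3-diol | CC(C)/C=C/[C@@H]1[C@](O)(/C=C/OCc2ccc(OC)cc2)CCC[C@@]1(C)O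
A2 | alternative 1 | ten-membered dienyl triflate with C6 PMB ether and free C10 hydroxyl | CC(C)[C@H]1/C=C/[C@](C)(O)CCC/C(OS(=O)(=O)C(F)(F)F)=C\[C@@H]1OCc2ccc(OC)cc2
A3 | alternative 2 | open-chain C2 phenyl sulfone with C6 TBS ether and terminal 2-methyl-2-alkenyloxirane | CC(C)[C@H]([C@@H](O[Si](C)(C)C(C)(C)C)/C=C(/C)CCS(=O)(=O)c1ccccc1)/C=C/[C@@]1(C)CO1
A4 | alternative 2 | macrocyclic C10 alcohol carrying the C2 phenylsulfonyl group (both C2 epimers) | CC(C)[C@H]1/C=C/[C@](C)(O)CC(S(=O)(=O)c2ccccc2)C/C(C)=C\[C@@H]1O[Si](C)(C)C(C)(C)C
A5 | alternative 3 | open-chain C4 methyl ketone / C5 aldehyde with C6 PMB ether and C10 triethylsilyl ether | CC(C)[C@@H](/C=C/[C@](C)(O[Si](CC)(CC)CC)CCCC(C)=O)[C@@H](OCc1ccc(OC)cc1)C=O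
A6 | alternative 3 | macrocyclic diene with C6 PMB ether and C10 triethylsilyl ether | CC(C)[C@H]1/C=C/[C@](C)(O[Si](CC)(CC)CC)CCC/C(C)=C\[C@@H]1OCc2ccc(OC)cc2
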